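**Plan**
- Retrosynthetic cuts: the two ester C–O bonds at C8 and C9; C7–isopropenyl (epoxide opening); C1–C10 of ring B (oxidative union of two enol ethers); C4–CH3 (conjugate addition); C3=C4 (Wittig); C5–C10 and C6–C7 of ring A (Diels–Alder).
- Forward order: ring A by Diels–Alder, side chain C4–C1 attached and methylated, ring A raised to the enone, ring B closed by anodic coupling, then C9, C8 and C7 functionalised and acylated.
- Enabling feature: the ring-B ketone C2 and the ring-A oxygen at C9 are 1,4-related through C1–C10. Both carbons are α to a carbonyl, so the bond is an umpoled enol ether/enol ether coupling, and C10 sits next to the quaternary C5 that carries the tether.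
- Stereochemistry: C5 from a catalytic asymmetric Diels–Alder reaction; C4 from a copper-catalysed asymmetric methyl addition; C10 from the enforced cis ring closure; C9, C8 and C7 by substrate control on the cis-decalin (convex-face hydride, hydroxyl-directed epoxidation, anti epoxide opening); the ester stereocentre from (R)-2-methylbutanoic acid.

Key step: step 8

Remarks: locants follow the eremophilane numbering of the target (C1–C10 ring carbons, C2 ketone, methyls on C4 and C5, isopropenyl on C7, esters on C8 and C9). α is the face of the cis-decalin that carries the C5 methyl group (and the C4 methyl, H-10 and the isopropenyl group); β is the opposite face. The 2-methylbutanoate in the given structure is (R)-configured and is introduced as such.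

Step 1
Reactants: 1 buta-1,3-diene; 2 methacrolein
Product: 3 (S)-1-methylcyclohex-3-ene-1-carbaldehyde
Conditions: chiral oxazaborolidinium triflimide (o-tolyl-CBS·HNTf2, 10 mol%), excess diene, CH2Cl2, −78 to −40 °C
Reagents that add atoms: none
Why: Catalytic enantioselective Diels–Alder reaction of an α-substituted acrolein with a chiral oxazaborolidinium Lewis acid; the catalyst shields one face of the coordinated s-trans enal, so the quaternary centre C5 is set by catalyst control (the catalyst enantiomer is chosen to give the S adduct).

Step 2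
Reactants: 3 (S)-1-methylcyclohex-3-ene-1-carbaldehyde; 4 1-(triphenylphosphoranylidene)propan-2-one
Product: 5 (E)-4-[(1S)-1-methylcyclohex-3-en-1-yl]but-3-en-2-one
Conditions: toluene, 100 °C
Reagents that add atoms: none
Why: Wittig olefination of a non-enolisable neopentyl aldehyde with a stabilised ylide should give the (E)-enone; no stereocentre is touched.

Step 3
Reactants: 5 (E)-4-[(1S)-1-methylcyclohex-3-en-1-yl]but-3-en-2-one; 6 methylmagnesium bromide
Product: 7 (4S)-4-[(1S)-1-methylcyclohex-3-en-1-yl]pentan-2-one
Conditions: CuBr·SMe2 (5 mol%), Josiphos-type ferrocenyl diphosphine (6 mol%, enantiomer giving 4S), slow addition of MeMgBr, t-BuOMe, −75 °C; aq. NH4Cl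
Reagents that add atoms: none
Why: Copper-catalysed enantioselective conjugate addition of a Grignard reagent to an acyclic (E)-enone; the chiral copper–diphosphine complex delivers methyl to one enantioface and sets C4 by catalyst control, the ring alkene being inert.

Step 4
Reactants: 7 (4S)-4-[(1S)-1-methylcyclohex-3-en-1-yl]pentan-2-one
Product: 8 (4S)-4-[(1S)-3,4-epoxy-1-methylcyclohexyl]pentan-2-one (C8–C9 epoxide; both faces)
Conditions: mCPBA, NaHCO3, CH2Cl2, 0 °C
Reagents that add atoms: 3-chloroperbenzoic acid, OOC(=O)c1cccc(Cl)c1
Why: Prilezhaev epoxidation of the only electron-rich alkene; the facial mixture is harmless because C9 becomes a carbonyl and C8 an sp2 carbon in steps 5 and 6.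

Step 5
Reactants: 8 (4S)-4-[(1S)-3,4-epoxy-1-methylcyclohexyl]pentan-2-one
Product: 10 (5S)-5-[(2S)-4-hydroxypentan-2-yl]-5-methylcyclohex-2-en-1-ol (epimers at both carbinol carbons), via hydroxy selenide 9 (not isolated)
Conditions: PhSeSePh, NaBH4 (excess), EtOH, 0 to 78 °C; then 30% H2O2, THF, 0 to 25 °C
Reagents that add atoms: none
Why: Epoxide-to-allylic-alcohol transposition by selenide opening and selenoxide syn-elimination: phenylselenide should open the epoxide trans-diaxially at C8, because attack at C9 would be 1,3-diaxial to a substituent on quaternary C5, and the selenoxide eliminates away from the carbinol to place the alkene at C7=C8 with oxygen on C9. Excess borohydride also reduces the methyl ketone, which step 6 restores, and the regioisomeric opening would give a separable constitutional isomer.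

Step 6
Reactants: 10 (5S)-5-[(2S)-4-hydroxypentan-2-yl]-5-methylcyclohex-2-en-1-ol
Product: 11 (5S)-5-methyl-5-[(2S)-4-oxopentan-2-yl]cyclohex-2-en-1-one
Conditions: TPAP (5 mol%), NMO, 4 Å MS, CH2Cl2, 25 °C
Reagents that add atoms: none
Why: Ley–Griffith oxidation of the allylic and the saturated secondary alcohol gives the ring enone and the methyl ketone in one operation; C4 and C5 are not enolisable positions.

Step 7
Reactants: 11 (5S)-5-methyl-5-[(2S)-4-oxopentan-2-yl]cyclohex-2-en-1-one
Product: 12 bis(trimethylsilyl) enol ether of 11 (ring 2-silyloxy-1,3-diene C7=C8–C9(OTMS)=C10 and side-chain enol ether C1=C2(OTMS))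
Conditions: TMSCl (6 equiv), then LDA (2.4 equiv), THF, −78 °C (in situ quench); Et3N, pentane, filtration
Reagents that add atoms: chlorotrimethylsilane, C[Si](C)(C)Cl
Why: Kinetic double enolisation with internal silyl quench: LDA removes the α′ proton at C10 of the enone (cross-conjugated dienolate, C8 being blocked by the enone) and a methyl proton at C1 of the methyl ketone, so both enol ethers are regiodefined.

Step 8
Reactants: 12 bis(trimethylsilyl) enol ether of 11
Product: 13 (4S,5R,10S)-4,5-dimethyl-cis-octal-7-ene-2,9-dione (cis-fused enedione)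
Conditions: constant-current electrolysis (2.1–2.2 F/mol), RVC anode, Pt cathode, undivided cell, 0.1 M LiClO4, MeCN/i-PrOH 4:1, 2,6-lutidine, 0 °C, 0.01 M substrate
Reagents that add atoms: none
Why: One-electron anodic oxidation of the more electron-rich cross-conjugated silyloxydiene gives a radical cation whose C10 terminus is attacked by C1 of the tethered silyl enol ether; desilylation of the C2 oxocarbenium ion, a second oxidation of the 9-silyloxyallyl radical and loss of the second silyl group release the 1,4-diketone (closest known types: anodic enol ether–enol ether coupling and the oxidative coupling of bis(silyl enol ethers) by cerium(IV) or copper(II)). Ring B closes in a 6-exo mode with respect to the oxidised C9=C10 bond, whereas attack at the other diene terminus C7 would need a bridged seven-membered ring. The new stereocentre C10 is controlled by quaternary C5: the four-atom tether can reach only the face of the flat dienyl system on which the C5–C4 bond stands, so C1 and C4 end up cis (H-10 syn to the C5 methyl). The step needs oxidation of the diene before the simple enol ether (lower oxidation potential), coupling only at C10 and C1 (secured by the two kinetically defined enol ethers), and retention of the kinetic cis fusion (buffered, non-basic electrolyte at 0 °C).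

Step 9
Reactants: 13 cis-fused enedione
Product: 14 C2 ethylene ketal of 13
Conditions: TMSOCH2CH2OTMS, TMSOTf (5 mol%), CH2Cl2, −78 °C; pyridine quench
Reagents that add atoms: 1,2-bis(trimethylsilyloxy)ethane, C[Si](C)(C)OCCO[Si](C)(C)C
Why: Silyl-triflate-catalysed ketalisation with the bis-silyl glycol ether is selective for the saturated C2 ketone over the conjugated C9 ketone at −78 °C, and the acid-free, cold conditions should not enolise C10.

Step 10
Reactants: 14 C2 ethylene ketal of 13
Product: 15 9β-hydroxy-Δ7-ene ketal (allylic alcohol)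
Conditions: NaBH4, CeCl3·7H2O, MeOH, −78 °C
Reagents that add atoms: none
Why: Luche 1,2-reduction; hydride should add to C9 from the convex α face of the cis-decalin, because the β face is covered by ring B, giving the 9β alcohol and removing the only epimerisable position (C10).

Step 11
Reactants: 15 9β-hydroxy-Δ7-ene ketal
Product: 16 7β,8β-epoxy-9β-hydroxy ketal
Conditions: VO(acac)2 (5 mol%), t-BuOOH, CH2Cl2, 0 to 25 °C
Reagents that add atoms: tert-butyl hydroperoxide, CC(C)(C)OO
Why: Vanadium-catalysed hydroxyl-directed epoxidation delivers oxygen within the vanadate ester to the alkene face syn to the 9-OH, which sets C8–O β (cis to C9–O) despite the concave environment.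

Step 12
Reactants: 16 7β,8β-epoxy-9β-hydroxy ketal; 17 isopropenylmagnesium bromide
Product: 18 7α-isopropenyl-8β,9β-diol ketal
Conditions: 17 (4 equiv), CuI (20 mol%), THF, −30 to 0 °C
Reagents that add atoms: none
Why: Copper-catalysed Grignard opening of the epoxide by SN2 attack with inversion (Fürst–Plattner trans-diaxial opening) at C7, the carbon distal to the alkoxide-bearing C9; attack at C8 would be next to the magnesium alkoxide and would force it axial against C4. The nucleophile enters from the convex α face, which gives 7α-isopropenyl and leaves the 8β hydroxyl.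

Step 13
Reactants: 18 7α-isopropenyl-8β,9β-diol ketal; 19 (R)-2-methylbutanoic acid
Product: 20 8-O-[(R)-2-methylbutanoyl] 9β-hydroxy ketal
Conditions: DCC, DMAP (cat.), CH2Cl2, 0 °C
Reagents that add atoms: none
Why: Steglich esterification; the equatorial C8 hydroxyl should react in preference to the axial C9 hydroxyl, which is flanked by the ring fusion and 1,3-diaxial to C4, and the mild conditions should not racemise the α-branched acid.

Step 14
Reactants: 20 8-O-[(R)-2-methylbutanoyl] 9β-hydroxy ketal; 21 tigloyl chloride
Product: 22 8-O-[(R)-2-methylbutanoyl] 9-O-tigloyl ketal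
Conditions: 21 (3 equiv), DMAP, pyridine, CH2Cl2, 40 °C
Reagents that add atoms: none
Why: DMAP-catalysed acylation of the remaining hindered secondary alcohol with the acid chloride; the (E)-configured tiglate is the stable geometry and is retained.

Step 15
Reactants: 22 8-O-[(R)-2-methylbutanoyl] 9-O-tigloyl ketal
Product: 23 CNP0312791.1
Conditions: PPTS, acetone/H2O, 55 °C
Reagents that add atoms: water, O
Why: Acid-catalysed ketal hydrolysis; both esters and the isopropenyl group tolerate the mild acid, and neither α-carbon of the freed C2 ketone (C1, C3) is a stereocentre.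

**Compound list**
1 | buta-1,3-diene | C=CC=C | starting material
2 | methacrolein (2-methylprop-2-enal) | CC(=C)C=O | starting material
3 | (S)-1-methylcyclohex-3-ene-1-carbaldehyde | O=C[C@@]1(C)CCC=CC1 | intermediate
4 | 1-(triphenylphosphoranylidene)propan-2-one | CC(=O)C=P(c1ccccc1)(c1ccccc1)c1ccccc1 | starting material
5 | (E)-4-[(1S)-1-methylcyclohex-3-en-1-yl]but-3-en-2-one | CC(=O)/C=C/[C@@]1(C)CCC=CC1 | intermediate
6 | methylmagnesium bromide | C[Mg]Br | starting material
7 | (4S)-4-[(1S)-1-methylcyclohex-3-en-1-yl]pentan-2-one | CC(=O)C[C@H](C)[C@@]1(C)CCC=CC1 | intermediate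
8 | (4S)-4-[(1S)-3,4-epoxy-1-methylcyclohexyl]pentan-2-one (C8–C9 epoxide; both epoxide faces) | CC(=O)C[C@H](C)[C@@]1(C)CCC2OC2C1 | intermediate
9 | trans-hydroxy selenide: C9-hydroxy, C8-phenylselanyl, side-chain carbinol (epimer mixture) | CC(O)C[C@H](C)[C@@]1(C)CCC([Se]c2ccccc2)C(O)C1 | intermediate
10 | (5S)-5-[(2S)-4-hydroxypentan-2-yl]-5-methylcyclohex-2-en-1-ol (epimers at both carbinol carbons) | CC(O)C[C@H](C)[C@@]1(C)CC=CC(O)C1 | intermediate
11 | (5S)-5-methyl-5-[(2S)-4-oxopentan-2-yl]cyclohex-2-en-1-one | CC(=O)C[C@H](C)[C@@]1(C)CC=CC(=O)C1 | intermediate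
12 | bis(trimethylsilyl) enol ether of 11 (ring 2-silyloxydiene, side-chain C1=C2 enol ether) | C=C(O[Si](C)(C)C)C[C@H](C)[C@@]1(C)CC=CC(O[Si](C)(C)C)=C1 | intermediate
13 | (4S,5R,10S)-4,5-dimethyl-cis-octal-7-ene-2,9-dione | C1=CC(=O)[C@H]2CC(=O)C[C@H](C)[C@@]2(C)C1 | intermediate
14 | C2 ethylene ketal of 13 | C1=CC(=O)[C@H]2CC3(OCCO3)C[C@H](C)[C@@]2(C)C1 | intermediate
15 | 9β-hydroxy-Δ7-ene C2 ketal | C1=C[C@@H](O)[C@H]2CC3(OCCO3)C[C@H](C)[C@@]2(C)C1 | intermediate
16 | 7β,8β-epoxy-9β-hydroxy C2 ketal | C1[C@H]2O[C@H]2[C@@H](O)[C@H]3CC4(OCCO4)C[C@H](C)[C@]31C | intermediate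
17 | isopropenylmagnesium bromide | CC(=C)[Mg]Br | starting material
18 | 7α-isopropenyl-8β,9β-dihydroxy C2 ketal | C=C(C)[C@H]1C[C@@]2(C)[C@H](CC3(OCCO3)C[C@@H]2C)[C@H](O)[C@@H]1O | intermediate
19 | (R)-2-methylbutanoic acid | CC[C@@H](C)C(=O)O | starting material
20 | 8-O-[(R)-2-methylbutanoyl]-9β-hydroxy C2 ketal | C=C(C)[C@H]1C[C@@]2(C)[C@H](CC3(OCCO3)C[C@@H]2C)[C@H](O)[C@@H]1OC(=O)[C@H](C)CC | intermediate
21 | tigloyl chloride ((E)-2-methylbut-2-enoyl chloride) | C/C=C(\C)C(=O)Cl | starting material
22 | 8-O-[(R)-2-methylbutanoyl]-9-O-tigloyl C2 ketal | C=C(C)[C@H]1C[C@@]2(C)[C@H](CC3(OCCO3)C[C@@H]2C)[C@H](OC(=O)/C(C)=C/C)[C@@H]1OC(=O)[C@H](C)CC | intermediate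
23 | CNP0312791.1 | C=C(C)[C@H]1C[C@@]2(C)[C@H](CC(=O)C[C@@H]2C)[C@H](OC(=O)/C(C)=C/C)[C@@H]1OC(=O)[C@H](C)CC | target

Total step count: 15. Longest linear sequence: 15 steps (1/2 to 23).

**Steps most likely to fail**

1. Step 8 (anodic ring closure). The silyl enol ethers may solvolyse before they are oxidised, the radical cation may couple between molecules instead of cyclising, or the product enone may be over-oxidised or lose the cis fusion by enolisation. The fallback makes the same C1–C10 bond from metal enolates and skips the silyl ethers. It sets out from 11: treatment with LDA (2.2 equiv, THF, −78 °C) should give the dilithium bis-enolate F1, and oxidation with anhydrous copper(II) chloride in DMF at −78 to 0 °C (intramolecular oxidative enolate coupling) should return to the route at 13.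

2. Step 3 (asymmetric methyl addition). Conjugate addition at the neopentyl β-carbon may be slow, so that uncatalysed 1,2-addition to the methyl ketone competes, and facial discrimination next to the quaternary centre may be poor. The fallback uses a stoichiometric auxiliary and sets out from 3. Horner–Wadsworth–Emmons reaction with diethyl {2-oxo-2-[(4S)-2-oxo-4-phenyl-1,3-oxazolidin-3-yl]ethyl}phosphonate (LiCl, i-Pr2NEt, MeCN) should give the N-enoyl oxazolidinone F2. Methylmagnesium bromide with CuBr·SMe2 (THF, −40 °C) should add anti to the phenyl group of the chelated imide to give the β-methyl imide F3. Transamidation (MeONHMe·HCl, Me3Al) should give the Weinreb amide F4, and methylmagnesium bromide then returns to the route at 7.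

3. Step 12 (epoxide opening). The opening may be sluggish because the incoming group is syn-axial to the C5 methyl, and attack may leak to C8 or the epoxide may isomerise to an allylic alcohol. The fallback replaces epoxide opening by conjugate addition and enolate oxidation and sets out from 14. The isopropenyl cuprate (from 17 and CuBr·SMe2) with TMSCl should add at C7 from the convex face to give the silyl enol ether F5. Rubottom oxidation (dimethyldioxirane, −78 °C; then dilute citric acid) should give the α-hydroxy ketone F6. Steglich esterification with 19 should give the keto ester F7; if the oxidation delivers the axial C8 epimer, C8 is equilibrated with DBU to the equatorial 8β ester. L-Selectride, attacking C9 from the α face, then returns to the route at 20.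

**Further compounds**
F1 | step 8 | dilithium bis-enolate of 11 | [Li]OC(=C)C[C@H](C)[C@@]1(C)CC=CC(O[Li])=C1
F2 | step 3 | (4S)-3-{(E)-3-[(1S)-1-methylcyclohex-3-en-1-yl]prop-2-enoyl}-4-phenyl-1,3-oxazolidin-2-one | O=C(/C=C/[C@@]1(C)CCC=CC1)N1[C@@H](c2ccccc2)COC1=O
F3 | step 3 | (4S)-3-{(3S)-3-[(1S)-1-methylcyclohex-3-en-1-yl]butanoyl}-4-phenyl-1,3-oxazolidin-2-one | O=C(C[C@H](C)[C@@]1(C)CCC=CC1)N1[C@@H](c2ccccc2)COC1=O
F4 | step 3 | (3S)-N-methoxy-N-methyl-3-[(1S)-1-methylcyclohex-3-en-1-yl]butanamide | CON(C)C(=O)C[C@H](C)[C@@]1(C)CCC=CC1
F5 | step 12 | 7α-isopropenyl 9-trimethylsilyloxy-Δ8-ene C2 ketal | C=C(C)[C@H]1C[C@@]2(C)[C@H](CC3(OCCO3)C[C@@H]2C)C(O[Si](C)(C)C)=C1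
F6 | step 12 | 7α-isopropenyl-8β-hydroxy-9-oxo C2 ketal | C=C(C)[C@H]1C[C@@]2(C)[C@H](CC3(OCCO3)C[C@@H]2C)C(=O)[C@@H]1O
F7 | step 12 | 7α-isopropenyl-8β-[(R)-2-methylbutanoyloxy]-9-oxo C2 ketal | C=C(C)[C@H]1C[C@@]2(C)[C@H](CC3(OCCO3)C[C@@H]2C)C(=O)[C@@H]1OC(=O)[C@H](C)CC
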